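**Plan**

- Ring A is numbered C1 (prenyl), C2 (OH), C3 (H), C4 (OH), C5 (CHO), C6 (aroyl). C6 is meta to both oxygens and next to the prenyl-bearing C1, which is ortho to O2. This is the pattern left when a nucleophile adds to C6 and an electrophile to C1 of a C1≡C6 aryne polarised by the O2 substituent.
- Retrosynthetic cuts: first C5–CHO (formylation of the free resorcinol ring A); then C6–C(=O) and C1–CH2 together (aryne, ring-B acyl-anion equivalent, prenyl bromide); then the ring-B ipso C–CHO bond (ortho-lithiation).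
- Forward: no ring is built. Bromofluoroarene 4 (3 steps) and dithiane 12 (5 steps) are joined with prenyl bromide in step 9. Dithiane hydrolysis, fluoride removal of the ring-A SEM groups, C5 formylation and acid removal of the ring-B MOM groups follow.
- Stereochemistry: the target has no stereocentre and no configurable double bond, so only regiochemistry needs control (aryne polarisation by O2; SEM on ring A against MOM on ring B to steer the formylation).

Key step: step 9

Remark: the target is achiral, so "single enantiomer" is read as the one constitution drawn. Ring A carries SEM and ring B carries MOM so that ring A alone can be unmasked before the formylation, because the two rings would otherwise be about equally reactive toward an electrophile.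

**Step 1**
Reactants: 1 1-fluoro-3,5-dimethoxybenzene
Product: 2 2-bromo-1-fluoro-3,5-dimethoxybenzene
Conditions: NBS (1.0 equiv), MeCN, 0 °C → rt
Reagents that add atoms: N-bromosuccinimide, O=C1CCC(=O)N1Br
Why: Electrophilic aromatic bromination of a resorcinol diether goes para to one methoxy and ortho to the other (here the carbon next to fluorine) and avoids the crowded carbon between the two methoxy groups, and one equivalent should stop at the monobromide.

**Step 2**
Reactants: 2 2-bromo-1-fluoro-3,5-dimethoxybenzene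
Product: 3 4-bromo-5-fluorobenzene-1,3-diol
Conditions: BBr3 (3 equiv), CH2Cl2, −78 °C → rt; H2O
Reagents that add atoms: none
Why: BBr3 demethylation (Lewis-acid cleavage of aryl methyl ethers) should free both phenols without touching the aryl C–Br and C–F bonds.

**Step 3**
Reactants: 3 4-bromo-5-fluorobenzene-1,3-diol
Product: 4 2-bromo-1-fluoro-3,5-bis{[2-(trimethylsilyl)ethoxy]methoxy}benzene
Conditions: SEMCl (2.5 equiv), i-Pr2NEt (3 equiv), CH2Cl2, 0 °C → rt
Reagents that add atoms: 2-(trimethylsilyl)ethoxymethyl chloride, C[Si](C)(C)CCOCCl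
Why: Williamson-type O-alkylation by the reactive α-chloro ether installs acetal groups that tolerate aryllithiums, polarise the later aryne as any alkoxy group does, and can be removed by fluoride while MOM ethers stay.

**Step 4**
Reactants: 5 orcinol (5-methylbenzene-1,3-diol)
Product: 6 1,3-bis(methoxymethoxy)-5-methylbenzene
Conditions: MOMCl (2.5 equiv), i-Pr2NEt (3 equiv), CH2Cl2, 0 °C → rt
Reagents that add atoms: chloromethyl methyl ether, COCCl
Why: Williamson-type O-alkylation of both phenols gives the bis-acetal needed as a directing group for the ortho-lithiation in step 6.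

**Step 5**
Reactants: 6 1,3-bis(methoxymethoxy)-5-methylbenzene
Product: 7 2-chloro-1,5-bis(methoxymethoxy)-3-methylbenzene
Conditions: NCS (1.0 equiv), DMF, rt
Reagents that add atoms: N-chlorosuccinimide, O=C1CCC(=O)N1Cl
Why: Electrophilic aromatic chlorination should go to the carbon ortho to methyl and para to one OMOM in preference to the hindered carbon between the two OMOM groups, and one equivalent limits dichlorination.

**Step 6**
Reactants: 7 2-chloro-1,5-bis(methoxymethoxy)-3-methylbenzene
Product: 9 3-chloro-2,6-bis(methoxymethoxy)-4-methylbenzaldehyde, via aryllithium 8 (not isolated)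
Conditions: n-BuLi (1.1 equiv), TMEDA, THF, −78 → 0 °C; DMF, −78 °C → rt; H2O
Reagents that add atoms: N,N-dimethylformamide, CN(C)C=O
Why: Directed ortho-metalation removes the doubly activated proton between the two OMOM groups (the chlorine has no ortho hydrogen and does not exchange with n-BuLi at this temperature), and the aryllithium is formylated by DMF.

**Step 7**
Reactants: 9 3-chloro-2,6-bis(methoxymethoxy)-4-methylbenzaldehyde; 10 propane-1,3-dithiol
Product: 11 4-chloro-2-(1,3-dithian-2-yl)-5-methylbenzene-1,3-diol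
Conditions: HS(CH2)3SH (3.5 equiv), BF3·OEt2 (0.5 equiv), CH2Cl2, 0 °C → rt
Reagents that add atoms: propane-1,3-dithiol (10), SCCCS
Why: Lewis-acid-catalysed thioacetalisation; because a thiol with a Lewis acid also cleaves aryl MOM ethers (their methylene leaves as 1,3-dithiane), excess dithiol is used to remove both MOM groups on purpose so that one defined product is isolated.

**Step 8**
Reactants: 11 4-chloro-2-(1,3-dithian-2-yl)-5-methylbenzene-1,3-diol
Product: 12 2-[3-chloro-2,6-bis(methoxymethoxy)-4-methylphenyl]-1,3-dithiane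
Conditions: NaH (2.4 equiv), MOMCl (2.4 equiv), DMF, 0 °C → rt
Reagents that add atoms: chloromethyl methyl ether, COCCl
Why: Williamson-type O-alkylation of the two phenoxides; NaH does not deprotonate the dithiane C–H, and the MOM ethers survive the lithiation and are removable last by mild acid.

**Step 9**
Reactants: 12 2-[3-chloro-2,6-bis(methoxymethoxy)-4-methylphenyl]-1,3-dithiane; 4 2-bromo-1-fluoro-3,5-bis{[2-(trimethylsilyl)ethoxy]methoxy}benzene; 13 prenyl bromide (1-bromo-3-methylbut-2-ene)
Product: 19 2-[3-chloro-2,6-bis(methoxymethoxy)-4-methylphenyl]-2-[2-(3-methylbut-2-en-1-yl)-3,5-bis{[2-(trimethylsilyl)ethoxy]methoxy}phenyl]-1,3-dithiane, via lithiated dithiane 14 (not isolated), via fluoroaryllithium 15 (not isolated), via aryne 16 (not isolated), via adduct aryllithium 17 (not isolated), via arylcopper 18 (not isolated)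
Conditions: 12 (1.3 equiv), n-BuLi (1.3 equiv), THF, −78 → −20 °C; separately 4, t-BuLi (2.0 equiv), THF–Et2O, −100 °C; cannulate the second solution into the first at −78 °C, warm to −20 °C; CuBr·SMe2 (1.5 equiv), −40 °C; prenyl bromide (3 equiv), −40 → 0 °C; aq. NH4Cl
Reagents that add atoms: prenyl bromide (13), CC(C)=CCBr
Why: n-BuLi deprotonates 12 at the dithiane carbon (14), t-BuLi exchanges the bromine of 4 (15; the second equivalent destroys t-BuBr so that no alkyl halide can quench 14), and on warming 15 loses LiF to give aryne 16, whose C6 is attacked by 14 to form the C6–C bond and the C1 aryllithium 17. Transmetalation to copper (18) and SN2 displacement on prenyl bromide then form the C1–CH2 bond in the same flask. The closest known reaction type is the carbolithiation of 3-alkoxyarynes by stabilised organolithiums with electrophilic trapping of the resulting ortho-alkoxyaryllithium (three-component aryne coupling), combined with the usual arylcopper prenylation of acetal-protected phenols. No ring is closed and no stereocentre is created. The step needs attack at C6 and not C1, which the σ-withdrawing O2 acetal secures by distorting the aryne and by stabilising and chelating the C1 carbanion (C6, flanked by H5, is also the less hindered end), and it needs α- and not γ-attack on the allylic bromide, which the bulk of 18 and the gem-dimethyl terminus of prenyl bromide secure. The quaternary dithiane carbon offers 17 neither an internal electrophile nor an acidic proton, provided 12 is fully deprotonated beforehand.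

**Step 10**
Reactants: 19 the diaryl dithiane from step 9
Product: 20 [3-chloro-2,6-bis(methoxymethoxy)-4-methylphenyl][2-(3-methylbut-2-en-1-yl)-3,5-bis{[2-(trimethylsilyl)ethoxy]methoxy}phenyl]methanone
Conditions: MeI (10 equiv), CaCO3 (4 equiv), MeCN–H2O (4:1), 45 °C
Reagents that add atoms: water, O
Why: Alkylative dithiane hydrolysis (S-methylation, ionisation to a doubly aryl-stabilised thionium ion, capture by water) is buffered and non-oxidising, so the alkene, the SEM and the MOM groups should survive.

**Step 11**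
Reactants: 20 the SEM/MOM-protected benzophenone
Product: 21 [3-chloro-2,6-bis(methoxymethoxy)-4-methylphenyl][3,5-dihydroxy-2-(3-methylbut-2-en-1-yl)phenyl]methanone
Conditions: TBAF (6 equiv), ethylenediamine (6 equiv), DMF, 60 °C; AcOH
Reagents that add atoms: none
Why: Fluoride attacks silicon and each SEM acetal fragments to phenoxide, ethene and formaldehyde (taken up by ethylenediamine), whereas MOM ethers are inert to fluoride, so only ring A is unmasked.

**Step 12**
Reactants: 21 the ring-A resorcinol benzophenone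
Product: 23 2-[3-chloro-2,6-bis(methoxymethoxy)-4-methylbenzoyl]-4,6-dihydroxy-3-(3-methylbut-2-en-1-yl)benzaldehyde, via iminium salt 22 (not isolated)
Conditions: POCl3 (1.5 equiv), DMF (5 equiv), MeCN, 0 °C → rt; aq. NaOAc, rt
Reagents that add atoms: N,N-dimethylformamide, CN(C)C=O; water, O
Why: Vilsmeier–Haack formylation should select the free resorcinol ring A over the chlorinated, acylated bis-ether ring B, and within ring A the carbon para to O2–H and ortho to O4–H (C5) is the usual site for a 5-substituted resorcinol, not C3 between the two oxygens.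

**Step 13**
Reactants: 23 the ring-B bis-MOM aldehyde
Product: 24 pestalone E, 2-(3-chloro-2,6-dihydroxy-4-methylbenzoyl)-4,6-dihydroxy-3-(3-methylbut-2-en-1-yl)benzaldehyde
Conditions: 2 M aq. HCl, THF, 0 °C → rt
Reagents that add atoms: none
Why: Acid-catalysed acetal hydrolysis; both remaining MOM ethers are ortho to the ketone and should cleave with carbonyl assistance under conditions mild enough to spare the prenyl group and the keto-aldehyde.

**Compound list**

1 | 1-fluoro-3,5-dimethoxybenzene | COc1cc(F)cc(OC)c1 | starting material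
2 | 2-bromo-1-fluoro-3,5-dimethoxybenzene | COc1cc(OC)c(Br)c(F)c1 | intermediate
3 | 4-bromo-5-fluorobenzene-1,3-diol | Oc1cc(O)c(Br)c(F)c1 | intermediate
4 | 2-bromo-1-fluoro-3,5-bis{[2-(trimethylsilyl)ethoxy]methoxy}benzene | C[Si](C)(C)CCOCOc1cc(OCOCC[Si](C)(C)C)c(Br)c(F)c1 | intermediate
5 | orcinol (5-methylbenzene-1,3-diol) | Cc1cc(O)cc(O)c1 | starting material
6 | 1,3-bis(methoxymethoxy)-5-methylbenzene | COCOc1cc(C)cc(OCOC)c1 | intermediate
7 | 2-chloro-1,5-bis(methoxymethoxy)-3-methylbenzene | COCOc1cc(C)c(Cl)c(OCOC)c1 | intermediate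
8 | [3-chloro-2,6-bis(methoxymethoxy)-4-methylphenyl]lithium | [Li]c1c(OCOC)cc(C)c(Cl)c1OCOC | intermediate (not isolated)
9 | 3-chloro-2,6-bis(methoxymethoxy)-4-methylbenzaldehyde | COCOc1cc(C)c(Cl)c(OCOC)c1C=O | intermediate
10 | propane-1,3-dithiol | SCCCS | starting material
11 | 4-chloro-2-(1,3-dithian-2-yl)-5-methylbenzene-1,3-diol | Cc1cc(O)c(C2SCCCS2)c(O)c1Cl | intermediate
12 | 2-[3-chloro-2,6-bis(methoxymethoxy)-4-methylphenyl]-1,3-dithiane | COCOc1cc(C)c(Cl)c(OCOC)c1C1SCCCS1 | intermediate
13 | prenyl bromide (1-bromo-3-methylbut-2-ene) | CC(C)=CCBr | starting material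
14 | {2-[3-chloro-2,6-bis(methoxymethoxy)-4-methylphenyl]-1,3-dithian-2-yl}lithium | [Li]C1(SCCCS1)c1c(OCOC)cc(C)c(Cl)c1OCOC | intermediate (not isolated)
15 | (2-fluoro-4,6-bis{[2-(trimethylsilyl)ethoxy]methoxy}phenyl)lithium | [Li]c1c(F)cc(OCOCC[Si](C)(C)C)cc1OCOCC[Si](C)(C)C | intermediate (not isolated)
16 | 1,2-didehydro-3,5-bis{[2-(trimethylsilyl)ethoxy]methoxy}benzene (aryne) | C[Si](C)(C)CCOCOC1=CC#CC(OCOCC[Si](C)(C)C)=C1 | intermediate (not isolated)
17 | (2-{2-[3-chloro-2,6-bis(methoxymethoxy)-4-methylphenyl]-1,3-dithian-2-yl}-4,6-bis{[2-(trimethylsilyl)ethoxy]methoxy}phenyl)lithium | [Li]c1c(OCOCC[Si](C)(C)C)cc(OCOCC[Si](C)(C)C)cc1C1(SCCCS1)c1c(OCOC)cc(C)c(Cl)c1OCOC | intermediate (not isolated)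
18 | the corresponding arylcopper(I) species | [Cu]c1c(OCOCC[Si](C)(C)C)cc(OCOCC[Si](C)(C)C)cc1C1(SCCCS1)c1c(OCOC)cc(C)c(Cl)c1OCOC | intermediate (not isolated)
19 | 2-[3-chloro-2,6-bis(methoxymethoxy)-4-methylphenyl]-2-[2-(3-methylbut-2-en-1-yl)-3,5-bis{[2-(trimethylsilyl)ethoxy]methoxy}phenyl]-1,3-dithiane | CC(C)=CCc1c(OCOCC[Si](C)(C)C)cc(OCOCC[Si](C)(C)C)cc1C1(SCCCS1)c1c(OCOC)cc(C)c(Cl)c1OCOC | intermediate
20 | [3-chloro-2,6-bis(methoxymethoxy)-4-methylphenyl][2-(3-methylbut-2-en-1-yl)-3,5-bis{[2-(trimethylsilyl)ethoxy]methoxy}phenyl]methanone | CC(C)=CCc1c(OCOCC[Si](C)(C)C)cc(OCOCC[Si](C)(C)C)cc1C(=O)c1c(OCOC)cc(C)c(Cl)c1OCOC | intermediate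
21 | [3-chloro-2,6-bis(methoxymethoxy)-4-methylphenyl][3,5-dihydroxy-2-(3-methylbut-2-en-1-yl)phenyl]methanone | CC(C)=CCc1c(O)cc(O)cc1C(=O)c1c(OCOC)cc(C)c(Cl)c1OCOC | intermediate
22 | N-{[2-(3-chloro-2,6-bis(methoxymethoxy)-4-methylbenzoyl)-4,6-dihydroxy-3-(3-methylbut-2-en-1-yl)phenyl]methylidene}-N-methylmethanaminium chloride | CC(C)=CCc1c(O)cc(O)c(C=[N+](C)C)c1C(=O)c1c(OCOC)cc(C)c(Cl)c1OCOC.[Cl-] | intermediate (not isolated)
23 | 2-[3-chloro-2,6-bis(methoxymethoxy)-4-methylbenzoyl]-4,6-dihydroxy-3-(3-methylbut-2-en-1-yl)benzaldehyde | CC(C)=CCc1c(O)cc(O)c(C=O)c1C(=O)c1c(OCOC)cc(C)c(Cl)c1OCOC | intermediate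
24 | pestalone E, 2-(3-chloro-2,6-dihydroxy-4-methylbenzoyl)-4,6-dihydroxy-3-(3-methylbut-2-en-1-yl)benzaldehyde | CC(C)=CCc1c(O)cc(O)c(C=O)c1C(=O)c1c(O)cc(C)c(Cl)c1O | target

**Step count**

Total: 13 steps. Longest linear sequence: 10 steps (orcinol 5 to 24, steps 4–13); the ring-A branch (steps 1–3) joins at step 9.

**Steps most likely to fail**

1. Step 9. The dithiane anion 14, flanked by two ortho acetals, may add to aryne 16 more slowly than the aryne is consumed by 15 or by proton sources, or the crowded arylcopper 18 may be protonated instead of alkylated.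
Fallback: the rings would be joined with normal polarity, setting out from 7 and returning at 20. Commercial 3,5-dihydroxybenzaldehyde would be converted with SEMCl/i-Pr2NEt into 3,5-bis{[2-(trimethylsilyl)ethoxy]methoxy}benzaldehyde F1 and brominated with NBS ortho to the formyl group to give 2-bromo-3,5-bis{[2-(trimethylsilyl)ethoxy]methoxy}benzaldehyde F2. With the aldehyde masked in situ as a lithium α-amino alkoxide (lithium N,N,N′-trimethylethylenediamide), bromine–lithium exchange (t-BuLi), CuBr·SMe2 and prenyl bromide 13 should give 2-(3-methylbut-2-en-1-yl)-3,5-bis{[2-(trimethylsilyl)ethoxy]methoxy}benzaldehyde F3 after aqueous work-up. Aryllithium 8, made from 7 as in step 6, would add to F3 to give racemic [3-chloro-2,6-bis(methoxymethoxy)-4-methylphenyl][2-(3-methylbut-2-en-1-yl)-3,5-bis{[2-(trimethylsilyl)ethoxy]methoxy}phenyl]methanol F4, and Dess–Martin oxidation of F4 would give ketone 20.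

2. Step 12. The chloroiminium electrophile may attack C3 or ring B, and HCl set free during the reaction may strip the ring-B MOM groups or close a chroman between O2 and the prenyl group.
Fallback: the formyl carbon would be brought in through a halogen, setting out from 21 and returning at 24. NBS (CH2Cl2, −78 °C) should brominate C5, para to O2–H, to give [2-bromo-3,5-dihydroxy-6-(3-methylbut-2-en-1-yl)phenyl][3-chloro-2,6-bis(methoxymethoxy)-4-methylphenyl]methanone F6. MOMCl/i-Pr2NEt would cap the phenols to give [2-bromo-3,5-bis(methoxymethoxy)-6-(3-methylbut-2-en-1-yl)phenyl][3-chloro-2,6-bis(methoxymethoxy)-4-methylphenyl]methanone F7. Bromine–magnesium exchange with i-PrMgCl·LiCl (the hindered, non-enolisable ketone should be tolerated) and DMF would give 2-[3-chloro-2,6-bis(methoxymethoxy)-4-methylbenzoyl]-4,6-bis(methoxymethoxy)-3-(3-methylbut-2-en-1-yl)benzaldehyde F8, and dilute HCl in THF would remove all four MOM groups to give 24.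

3. Step 11. Fluoride-induced fragmentation may stall at the hindered O2 acetal, and formaldehyde that escapes the scavenger may hydroxymethylate the electron-rich resorcinolate.
Fallback: the selective unmasking would be given up, setting out from 20 and returning at 24. Protic acid (HCl, MeOH–THF, 40 °C) would remove all four acetals to give (3-chloro-2,6-dihydroxy-4-methylphenyl)[3,5-dihydroxy-2-(3-methylbut-2-en-1-yl)phenyl]methanone F5. Vilsmeier–Haack formylation of F5 would then rely on ring B being deactivated by chlorine and by conjugation and hydrogen bonding of both its hydroxyls with the ketone, and would give 24 directly.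

**Further compounds**

F1 | step 9 | 3,5-bis{[2-(trimethylsilyl)ethoxy]methoxy}benzaldehyde | O=Cc1cc(OCOCC[Si](C)(C)C)cc(OCOCC[Si](C)(C)C)c1
F2 | step 9 | 2-bromo-3,5-bis{[2-(trimethylsilyl)ethoxy]methoxy}benzaldehyde | O=Cc1cc(OCOCC[Si](C)(C)C)cc(OCOCC[Si](C)(C)C)c1Br
F3 | step 9 | 2-(3-methylbut-2-en-1-yl)-3,5-bis{[2-(trimethylsilyl)ethoxy]methoxy}benzaldehyde | CC(C)=CCc1c(OCOCC[Si](C)(C)C)cc(OCOCC[Si](C)(C)C)cc1C=O
F4 | step 9 | [3-chloro-2,6-bis(methoxymethoxy)-4-methylphenyl][2-(3-methylbut-2-en-1-yl)-3,5-bis{[2-(trimethylsilyl)ethoxy]methoxy}phenyl]methanol (racemic) | CC(C)=CCc1c(OCOCC[Si](C)(C)C)cc(OCOCC[Si](C)(C)C)cc1C(O)c1c(OCOC)cc(C)c(Cl)c1OCOC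
F5 | step 11 | (3-chloro-2,6-dihydroxy-4-methylphenyl)[3,5-dihydroxy-2-(3-methylbut-2-en-1-yl)phenyl]methanone | CC(C)=CCc1c(O)cc(O)cc1C(=O)c1c(O)cc(C)c(Cl)c1O
F6 | step 12 | [2-bromo-3,5-dihydroxy-6-(3-methylbut-2-en-1-yl)phenyl][3-chloro-2,6-bis(methoxymethoxy)-4-methylphenyl]methanone | CC(C)=CCc1c(O)cc(O)c(Br)c1C(=O)c1c(OCOC)cc(C)c(Cl)c1OCOC
F7 | step 12 | [2-bromo-3,5-bis(methoxymethoxy)-6-(3-methylbut-2-en-1-yl)phenyl][3-chloro-2,6-bis(methoxymethoxy)-4-methylphenyl]methanone | CC(C)=CCc1c(OCOC)cc(OCOC)c(Br)c1C(=O)c1c(OCOC)cc(C)c(Cl)c1OCOC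
F8 | step 12 | 2-[3-chloro-2,6-bis(methoxymethoxy)-4-methylbenzoyl]-4,6-bis(methoxymethoxy)-3-(3-methylbut-2-en-1-yl)benzaldehyde | CC(C)=CCc1c(OCOC)cc(OCOC)c(C=O)c1C(=O)c1c(OCOC)cc(C)c(Cl)c1OCOC
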